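**Retrosynthetic overview**

1. Ring C is closed last by making the aryl–acyl bond C4–C4a: the flavanone is cut back to an open-chain (S)-3-aryloxy-3-phenylpropanoic S-2-pyridyl thioester whose ring A carries bromine at C4a. The two electrophilic carbons (thioester C4, bromine-bearing C4a) are joined reductively with nickel, without acid or base.
2. Enabling feature: C4a–Br lies ortho to the ether oxygen O1 on C8a of ring A and para to the C7 hydroxyl, and the O1–C2–C3 tether holds C4 so that only the six-membered ring C can form. The C6/C8 prenyl alkenes, the C7–OH and the labile benzylic C2–O1 stereocentre are not touched.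
3. The C6 and C8 prenyl groups go back to two C–I bonds (two-fold Stille coupling). The iodines are placed ortho to the free C7–OH, whose para position C4a is already blocked by the bromine.
4. The C2–O1 bond and the (S) configuration come from a Mitsunobu inversion of an (R)-3-hydroxy-3-phenylpropanoate with a 2-bromo-5-silyloxyphenol made from 4-bromoresorcinol.
5. Ring order: ring A and the phenyl ring B come with the starting materials; ring C is the only ring formed (step 8).

Key step: step 8

Remark: the target is taken as the (2S) enantiomer encoded by the SMILES, and the C7 hydroxyl, once flanked by two ortho substituents, is assumed to need no protection after step 3.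

**Route**

Step 1
Reactants: 1 4-bromobenzene-1,3-diol (4-bromoresorcinol)
Product: 2 2-bromo-5-[(triisopropylsilyl)oxy]phenol
Conditions: i-Pr3SiCl (1.0 equiv), imidazole (2 equiv), CH2Cl2/DMF, −20 → 0 °C
Reagents that add atoms: chlorotriisopropylsilane, CC(C)[Si](Cl)(C(C)C)C(C)C
Why: Silylation with a bulky chlorosilane is sterically controlled and should take place at the unhindered hydroxyl para to bromine, leaving free the hydroxyl next to bromine that later becomes O1; no stereocentre is formed.

Step 2
Reactants: 2 2-bromo-5-[(triisopropylsilyl)oxy]phenol; 3 ethyl (3R)-3-hydroxy-3-phenylpropanoate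
Product: 4 ethyl (3S)-3-{2-bromo-5-[(triisopropylsilyl)oxy]phenoxy}-3-phenylpropanoate
Conditions: PPh3, diisopropyl azodicarboxylate, toluene, 0 °C → rt
Reagents that add atoms: none
Why: Mitsunobu etherification: the acidic ortho-bromophenol displaces the phosphonium-activated benzylic alcohol in an SN2 reaction with inversion, so that the (R)-carbinol of 3 becomes the (S)-aryl ether carbon that ends up as C2.

Step 3
Reactants: 4 ethyl (3S)-3-{2-bromo-5-[(triisopropylsilyl)oxy]phenoxy}-3-phenylpropanoate
Product: 5 ethyl (3S)-3-(2-bromo-5-hydroxyphenoxy)-3-phenylpropanoate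
Conditions: Bu4NF (1.2 equiv), AcOH (1.2 equiv), THF, 0 °C
Reagents that add atoms: none
Why: Fluoride-induced cleavage of the aryl silyl ether, buffered with acetic acid so that the β-aryloxy ester is not exposed to base (no E1cB loss of the phenoxide), frees the hydroxyl that directs the next step.

Step 4
Reactants: 5 ethyl (3S)-3-(2-bromo-5-hydroxyphenoxy)-3-phenylpropanoate
Product: 6 ethyl (3S)-3-(6-bromo-3-hydroxy-2,4-diiodophenoxy)-3-phenylpropanoate
Conditions: N-iodosuccinimide (2.2 equiv), TsOH·H2O (cat.), MeCN, 0 °C → rt
Reagents that add atoms: N-iodosuccinimide, O=C1CCC(=O)N1I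
Why: Electrophilic aromatic iodination directed by the free hydroxyl, whose para position is blocked by bromine, should place iodine at both ortho positions (the future C6 and C8), the only other ring CH being meta to both oxygens and unreactive.

Step 5
Reactants: 6 ethyl (3S)-3-(6-bromo-3-hydroxy-2,4-diiodophenoxy)-3-phenylpropanoate; 7 tributyl(3-methylbut-2-en-1-yl)stannane (2.4 equiv)
Product: 8 ethyl (3S)-3-[6-bromo-3-hydroxy-2,4-bis(3-methylbut-2-en-1-yl)phenoxy]-3-phenylpropanoate
Conditions: Pd2(dba)3 (cat.), tri(2-furyl)phosphine, CuI (cat.), DMF, 60 °C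
Reagents that add atoms: none
Why: Two-fold Stille coupling: zerovalent palladium inserts into the C–I bonds far more readily than into the electron-rich, ortho-alkoxy C–Br bond, and the allylstannane should transfer the prenyl group with bond formation at its unsubstituted terminus under neutral conditions that leave the β-aryloxy ester and C2 untouched.

Step 6
Reactants: 8 ethyl (3S)-3-[6-bromo-3-hydroxy-2,4-bis(3-methylbut-2-en-1-yl)phenoxy]-3-phenylpropanoate
Product: 9 (3S)-3-[6-bromo-3-hydroxy-2,4-bis(3-methylbut-2-en-1-yl)phenoxy]-3-phenylpropanoic acid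
Conditions: LiOH·H2O (3 equiv), THF/H2O, 0 °C → rt; then 1 M HCl to pH 3–4, 0 °C
Reagents that add atoms: lithium hydroxide, [Li+].[OH-]
Why: Ester saponification at low temperature; under the basic conditions the ring is a phenoxide and hence a poor leaving group, which should suppress E1cB cleavage of the C2–O1 bond, and the brief mild acidification spares the prenyl groups.

Step 7
Reactants: 9 (3S)-3-[6-bromo-3-hydroxy-2,4-bis(3-methylbut-2-en-1-yl)phenoxy]-3-phenylpropanoic acid
Product: 10 S-pyridin-2-yl (3S)-3-[6-bromo-3-hydroxy-2,4-bis(3-methylbut-2-en-1-yl)phenoxy]-3-phenylpropanethioate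
Conditions: 2,2'-dipyridyl disulfide, PPh3, CH2Cl2, rt
Reagents that add atoms: 2,2'-dipyridyl disulfide, c1ccc(SSc2ccccn2)nc1
Why: Redox condensation of the acid with 2,2'-dipyridyl disulfide and triphenylphosphine gives the activated thioester under neutral conditions, the hindered phenol between two prenyl groups being too poor a nucleophile to compete.

Step 8
Reactants: 10 S-pyridin-2-yl (3S)-3-[6-bromo-3-hydroxy-2,4-bis(3-methylbut-2-en-1-yl)phenoxy]-3-phenylpropanethioate
Product: 11 (2S)-7-hydroxy-6,8-bis(3-methylbut-2-en-1-yl)-2-phenyl-2,3-dihydro-4H-chromen-4-one (7-hydroxy-6,8-diprenylflavanone)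
Conditions: NiBr2(dme) (20 mol %), 4,4'-di-tert-butyl-2,2'-bipyridine (24 mol %), Zn dust (3 equiv), N,N-dimethylacetamide, 0.01 M, rt
Reagents that add atoms: none
Why: Proposed new method: an intramolecular nickel-catalysed reductive cross-electrophile acylation, in which zerovalent nickel (from NiBr2(dme), the bipyridine and zinc) should insert into the C(acyl)–S bond of the 2-pyridyl thioester with help of the pyridine nitrogen, the acyl complex of divalent nickel is reduced by zinc to the monovalent state, adds oxidatively to the C4a–Br bond held next to it, and the trivalent aryl(acyl)nickel species eliminates reductively to form C4–C4a. The closest known reaction type is the intermolecular nickel-catalysed reductive ketone synthesis from organic halides and 2-pyridyl thioesters or other activated carboxylic acid derivatives, with the Parham cyclization as its polar, strongly basic counterpart; new here is the ring-closing use on an electron-rich aryl bromide that carries a β-aryloxy acyl chain. Ring C closes as a six-membered ring by reductive elimination from a seven-membered nickelacycle (Ni, C4, C3, C2, O1, C8a, C4a), formally a 6-exo-trig acyl substitution. No stereocentre is created: C2 is carried over unchanged from 10, because without acid or base neither ionization of the benzylic C2–O1 bond nor enolization with retro-oxa-Michael opening can occur. The step needs chemoselectivity (ring closure before protodebromination, before decarbonylation with loss of the aryloxide, and before intermolecular coupling) and site selectivity; the first is secured by the ortho placement of C4a–Br next to the O1 tether, the fast thioester activation, room temperature and high dilution, the second by the bromine that marks C4a as the only reactive ring carbon, while the trisubstituted prenyl alkenes and the hindered C7 hydroxyl should be inert to nickel and zinc.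

**Compound list**

1 | 4-bromobenzene-1,3-diol (4-bromoresorcinol) | Oc1ccc(Br)c(O)c1 | starting material
2 | 2-bromo-5-[(triisopropylsilyl)oxy]phenol | CC(C)[Si](Oc1ccc(Br)c(O)c1)(C(C)C)C(C)C | intermediate
3 | ethyl (3R)-3-hydroxy-3-phenylpropanoate | CCOC(=O)C[C@@H](O)c1ccccc1 | starting material
4 | ethyl (3S)-3-{2-bromo-5-[(triisopropylsilyl)oxy]phenoxy}-3-phenylpropanoate | CCOC(=O)C[C@H](Oc1cc(O[Si](C(C)C)(C(C)C)C(C)C)ccc1Br)c1ccccc1 | intermediate
5 | ethyl (3S)-3-(2-bromo-5-hydroxyphenoxy)-3-phenylpropanoate | CCOC(=O)C[C@H](Oc1cc(O)ccc1Br)c1ccccc1 | intermediate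
6 | ethyl (3S)-3-(6-bromo-3-hydroxy-2,4-diiodophenoxy)-3-phenylpropanoate | CCOC(=O)C[C@H](Oc1c(I)c(O)c(I)cc1Br)c1ccccc1 | intermediate
7 | tributyl(3-methylbut-2-en-1-yl)stannane | CCCC[Sn](CCCC)(CCCC)CC=C(C)C | starting material
8 | ethyl (3S)-3-[6-bromo-3-hydroxy-2,4-bis(3-methylbut-2-en-1-yl)phenoxy]-3-phenylpropanoate | CCOC(=O)C[C@H](Oc1c(CC=C(C)C)c(O)c(CC=C(C)C)cc1Br)c1ccccc1 | intermediate
9 | (3S)-3-[6-bromo-3-hydroxy-2,4-bis(3-methylbut-2-en-1-yl)phenoxy]-3-phenylpropanoic acid | OC(=O)C[C@H](Oc1c(CC=C(C)C)c(O)c(CC=C(C)C)cc1Br)c1ccccc1 | intermediate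
10 | S-pyridin-2-yl (3S)-3-[6-bromo-3-hydroxy-2,4-bis(3-methylbut-2-en-1-yl)phenoxy]-3-phenylpropanethioate | O=C(Sc1ccccn1)C[C@H](Oc1c(CC=C(C)C)c(O)c(CC=C(C)C)cc1Br)c1ccccc1 | intermediate
11 | (2S)-7-hydroxy-6,8-bis(3-methylbut-2-en-1-yl)-2-phenyl-2,3-dihydro-4H-chromen-4-one | CC(C)=CCc1cc2c(c(CC=C(C)C)c1O)O[C@H](c1ccccc1)CC2=O | target

**Step count**

Total steps: 8. Longest linear sequence: 8 steps (1 → 11).

**Steps most likely to fail, with fallbacks**

Step 8 (proposed new method). The aryl–nickel intermediate may be protonated by the free phenol (protodebromination), the acyl–nickel species may lose CO and then expel the aryloxide, or the coupling may become intermolecular. The fallback uses known chemistry, sets out from 9 and comes back at 11. Acid 9 is condensed with N,O-dimethylhydroxylamine hydrochloride (EDC·HCl, HOBt, N-methylmorpholine, CH2Cl2, 0 °C → rt) to the Weinreb amide (3S)-3-[6-bromo-3-hydroxy-2,4-bis(3-methylbut-2-en-1-yl)phenoxy]-N-methoxy-N-methyl-3-phenylpropanamide F1. After deprotonation of the phenol with NaH (THF, 0 °C), bromine–lithium exchange with t-BuLi (2.2 equiv, −90 °C) and intramolecular attack of the C4a carbanion on the amide carbonyl (Parham cyclization) should give 11 on NH4Cl work-up. The chelated amide adduct prevents over-addition, and the low temperature keeps the C2–O1 bond intact.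

Step 2. The benzylic β-hydroxy ester may dehydrate to the cinnamate under Mitsunobu activation, and partial ionization at the benzylic carbon would erode the stereochemical fidelity of the inversion. The fallback sets the stereocentre by catalysis instead; it sets out from 2 and comes back at 4. Conjugate addition of phenol 2 to ethyl 3-phenylprop-2-ynoate (Cs2CO3 cat., MeCN, 40 °C) should give the enol ether ethyl (2Z)-3-{2-bromo-5-[(triisopropylsilyl)oxy]phenoxy}-3-phenylprop-2-enoate F2. Asymmetric hydrogenation of its ester-conjugated double bond with [Rh(cod)2]BF4 and a chiral bisphosphine (DuPhos type, ligand enantiomer chosen so that hydrogen is delivered to the face giving the (S) centre; H2, CH2Cl2/MeOH, rt) should then give 4. The aryl bromide and silyl ether are expected to survive.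

Step 5. The second coupling at the hindered position between the two oxygens may stall, allylic transposition may give the branched 1,1-dimethylallyl isomer, and protodeiodination or insertion into the C–Br bond may compete. The fallback replaces cross-coupling by sigmatropic chemistry, needs no iodination, sets out from 5 and comes back at 8.
- Phenol 5 is O-alkylated with methyl 2-methylbut-3-en-2-yl carbonate under zerovalent palladium catalysis (Pd(PPh3)4, THF, 0 °C → rt) to the tertiary ether ethyl (3S)-3-{2-bromo-5-[(2-methylbut-3-en-2-yl)oxy]phenoxy}-3-phenylpropanoate F3.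
- Aromatic Claisen rearrangement (Eu(fod)3 cat., CHCl3, 60 °C, or N,N-diethylaniline, 150 °C) should give the two ortho-prenyl phenols ethyl (3S)-3-[2-bromo-5-hydroxy-4-(3-methylbut-2-en-1-yl)phenoxy]-3-phenylpropanoate F4 and ethyl (3S)-3-[6-bromo-3-hydroxy-2-(3-methylbut-2-en-1-yl)phenoxy]-3-phenylpropanoate F5, which need not be separated.
- A second O-alkylation under the same conditions gives ethyl (3S)-3-{2-bromo-4-(3-methylbut-2-en-1-yl)-5-[(2-methylbut-3-en-2-yl)oxy]phenoxy}-3-phenylpropanoate F6 and ethyl (3S)-3-{6-bromo-2-(3-methylbut-2-en-1-yl)-3-[(2-methylbut-3-en-2-yl)oxy]phenoxy}-3-phenylpropanoate F7.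
- A second Claisen rearrangement can now go only to the one free ortho position (the para position is blocked by bromine), so both isomers should converge on 8.

**Further compounds**

F1 | step 8 | (3S)-3-[6-bromo-3-hydroxy-2,4-bis(3-methylbut-2-en-1-yl)phenoxy]-N-methoxy-N-methyl-3-phenylpropanamide | CON(C)C(=O)C[C@H](Oc1c(CC=C(C)C)c(O)c(CC=C(C)C)cc1Br)c1ccccc1
F2 | step 2 | ethyl (2Z)-3-{2-bromo-5-[(triisopropylsilyl)oxy]phenoxy}-3-phenylprop-2-enoate | CCOC(=O)/C=C(\Oc1cc(O[Si](C(C)C)(C(C)C)C(C)C)ccc1Br)c1ccccc1
F3 | step 5 | ethyl (3S)-3-{2-bromo-5-[(2-methylbut-3-en-2-yl)oxy]phenoxy}-3-phenylpropanoate | CCOC(=O)C[C@H](Oc1cc(OC(C)(C)C=C)ccc1Br)c1ccccc1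
F4 | step 5 | ethyl (3S)-3-[2-bromo-5-hydroxy-4-(3-methylbut-2-en-1-yl)phenoxy]-3-phenylpropanoate | CCOC(=O)C[C@H](Oc1cc(O)c(CC=C(C)C)cc1Br)c1ccccc1
F5 | step 5 | ethyl (3S)-3-[6-bromo-3-hydroxy-2-(3-methylbut-2-en-1-yl)phenoxy]-3-phenylpropanoate | CCOC(=O)C[C@H](Oc1c(CC=C(C)C)c(O)ccc1Br)c1ccccc1
F6 | step 5 | ethyl (3S)-3-{2-bromo-4-(3-methylbut-2-en-1-yl)-5-[(2-methylbut-3-en-2-yl)oxy]phenoxy}-3-phenylpropanoate | CCOC(=O)C[C@H](Oc1cc(OC(C)(C)C=C)c(CC=C(C)C)cc1Br)c1ccccc1
F7 | step 5 | ethyl (3S)-3-{6-bromo-2-(3-methylbut-2-en-1-yl)-3-[(2-methylbut-3-en-2-yl)oxy]phenoxy}-3-phenylpropanoate | CCOC(=O)C[C@H](Oc1c(CC=C(C)C)c(OC(C)(C)C=C)ccc1Br)c1ccccc1
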